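**Retrosynthetic overview**
1. Target ⇒ one-pot removal of the tert-butyl ester and TBS ether ⇐ C8-selective Yamaguchi acylation of diol 17 with Z-acid 24 (from but-2-yn-1-ol, Ac2O and CO).
2. Diol 17 ⇒ C6 ketone 16. The C5 and C7 side chains sit equatorial next to the carbonyl, and hydride attack anti to the axial C10 methyl gives the axial C6–OH.
3. Key step: the C7–C11 bond forms by radical titanium/nickel reductive coupling of α,β-epoxy ketone 13 with 2-bromoacrylate 15. The same step releases C8–OH.
4. 13 ⇒ radical nickel Negishi coupling (C5–C4) of α-bromo epoxy ketone 8 ⇐ catalyst-controlled epoxidation of enone 5.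
5. Rings: the single carbocycle is carried intact from 3-methylcyclohexenone, with C10 set by asymmetric vinyl conjugate addition. A transient oxirane is fused on in step 3 and opened in step 8.

Assumption: atoms carry elemane numbering (ring C5–C10; C10 quaternary, C6 carbinol, C7 acrylate carbon, C8 ester carbon), and "up" is the face of the C10 methyl group.

**Step 1**
Reactants: 1 3-methylcyclohex-2-en-1-one; 2 vinylmagnesium bromide
Product: 4 (R)-3-ethenyl-3-methylcyclohexan-1-one, via bromomagnesium enolate 3 (not isolated)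
Conditions: CH2=CHMgBr (1.2 equiv), Cu(OTf)2 (3 mol %), chiral hydroxyalkyl-imidazolinium salt (NHC precursor, 4 mol %), Et2O, −30 °C; aq NH4Cl
Reagents that add atoms: none
Why: Copper–NHC-catalysed enantioselective conjugate addition of a Grignard reagent to a β-substituted cyclic enone, in which the chiral carbene picks the enone face and sets quaternary C10 (R here, methyl up and vinyl down).

**Step 2**
Reactants: 4 (R)-3-ethenyl-3-methylcyclohexan-1-one
Product: 5 (R)-5-ethenyl-5-methylcyclohex-2-en-1-one
Conditions: IBX (1.5 equiv), DMSO, 70 °C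
Reagents that add atoms: none
Why: IBX-mediated α,β-dehydrogenation through the enol can only create C7=C8 because C10 is quaternary, and no stereocentre is touched.

**Step 3**
Reactants: 5 (R)-5-ethenyl-5-methylcyclohex-2-en-1-one
Product: 6 (1S,4R,6S)-4-ethenyl-4-methyl-7-oxabicyclo[4.1.0]heptan-2-one (epoxide down)
Conditions: 9-amino-9-deoxy-epi-quinine (10 mol %), CF3CO2H (20 mol %), 50% aq H2O2 (1.5 equiv), dioxane, 35 °C
Reagents that add atoms: hydrogen peroxide, OO
Why: Asymmetric Weitz–Scheffer epoxidation under iminium catalysis by a primary cinchona amine salt, where methyl and vinyl at C10 give almost no facial bias, so the catalyst (or its quinidine-derived counterpart if needed) decides the face and puts C7–O and C8–O down, anti to the methyl.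

**Step 4**
Reactants: 6 epoxy ketone
Product: 8 3-bromo epoxy ketone (bromine at C5; both C5 epimers; other centres as in 6), via lithium enolate 7 (not isolated)
Conditions: LiN(SiMe3)2, THF, −78 °C; NBS, −78 °C; H2O
Reagents that add atoms: N-bromosuccinimide, O=C1CCC(=O)N1Br
Why: Kinetic α′-deprotonation (C5 is the only enolisable position) followed by electrophilic bromination of the enolate, and the C5 configuration does not matter because the next step erases it.

**Step 5**
Reactants: 9 2-bromoprop-2-en-1-ol
Product: 10 (2-bromoallyloxy)(tert-butyl)dimethylsilane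
Conditions: TBSCl, imidazole, CH2Cl2, 0 °C to rt
Reagents that add atoms: tert-butyldimethylsilyl chloride, CC(C)(C)[Si](C)(C)Cl
Why: Standard silyl ether protection of the future C15 hydroxyl, with no stereocentre involved.

**Step 6**
Reactants: 8 3-bromo epoxy ketone; 10 (2-bromoallyloxy)(tert-butyl)dimethylsilane
Product: 13 epoxy ketone carrying the 3-(TBS-oxy)prop-1-en-2-yl group at C5 (side chain up; epoxide down), via alkenyllithium 11 (not isolated), via alkenylzinc bromide 12 (not isolated)
Conditions: 10, t-BuLi (2 equiv), Et2O, −78 °C; ZnBr2, THF, to 0 °C; 8, NiCl2(dme) (10 mol %), 2,6-bis(oxazolin-2-yl)pyridine (13 mol %), THF/glyme, −20 °C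
Reagents that add atoms: none
Why: Nickel-catalysed Negishi coupling of an α-bromo ketone runs by bromine abstraction at monovalent nickel and capture of the planar C5 α-keto radical, so the neopentyl site is tolerated, and the still epimerisable C5 settles with its side chain equatorial (up, cis to the methyl, away from an axial vinyl clashing with the epoxide).

**Step 7**
Reactants: 14 2-bromoacrylic acid
Product: 15 tert-butyl 2-bromoacrylate
Conditions: tert-butyl 2,2,2-trichloroacetimidate, BF3·OEt2 (cat.), cyclohexane/CH2Cl2, rt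
Reagents that add atoms: tert-butyl 2,2,2-trichloroacetimidate, CC(C)(C)OC(=N)C(Cl)(Cl)Cl
Why: Acid-catalysed imidate tert-butylation protects the acid as a bulky ester that later resists lactonisation by the cis C6–OH.

**Step 8 (key step)**
Reactants: 13 C5-alkenyl epoxy ketone; 15 tert-butyl 2-bromoacrylate
Product: 16 β-hydroxy ketone: tert-butyl 2-(ring-C7)acrylate with C6=O (C8–OH down; C7 and C5 side chains up; methyl up)
Conditions: 15 (1.5 equiv, slow addition), NiCl2(dme) (10 mol %), 4,4′-di-tert-butyl-2,2′-bipyridine (10 mol %), Cp2TiCl2 (20 mol %), Mn powder (3 equiv), Et3N·HCl (1.5 equiv), DMPU/THF, rt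
Reagents that add atoms: none
Why: Proposed new method: trivalent titanium (Cp2TiCl from Cp2TiCl2/Mn) opens the α,β-epoxy ketone by single-electron transfer at C7–O to give the C8 titanium alkoxide and an electrophilic C7 α-keto radical; this radical is polarity-mismatched for Giese addition to the electron-poor bromoacrylate and is instead captured by the divalent alkenylnickel bromide formed from 15, and reductive elimination makes C7–C11 anti to the C8–O–Ti group (side chain up, equatorial, also the thermodynamic epimer next to the ketone); the closest known reaction types are titanium/nickel co-catalysed cross-electrophile coupling of epoxides with aryl or alkenyl halides and titanocene-mediated reductive opening of α,β-epoxy ketones.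

**Step 9**
Reactants: 16 β-hydroxy ketone
Product: 17 C6,C8-diol (C6–OH up and axial; C8–OH down and equatorial)
Conditions: NaBH4, CeCl3·7H2O, MeOH, −78 °C
Reagents that add atoms: none
Why: In this Luche reduction the axial C10 methyl blocks the top face of the C6 carbonyl, so hydride enters from below and gives the axial alcohol cis to both neighbours, while CeCl3 suppresses conjugate reduction and enolisation.

**Step 10**
Reactants: 18 but-2-yn-1-ol
Product: 20 (Z)-3-iodobut-2-en-1-ol, via cyclic vinylalanate 19 (not isolated)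
Conditions: NaAlH2(OCH2CH2OMe)2, THF, 0 °C to rt; I2, −78 to 0 °C; aqueous work-up
Reagents that add atoms: iodine, II
Why: Alkoxide-directed trans-hydroalumination of the propargylic alcohol and iodinolysis with retention give only the Z-iodoalkene.

**Step 11**
Reactants: 20 (Z)-3-iodobut-2-en-1-ol; 21 acetic anhydride
Product: 22 (Z)-3-iodobut-2-en-1-yl acetate
Conditions: Ac2O, pyridine, CH2Cl2, 0 °C
Reagents that add atoms: none
Why: Simple O-acetylation installs the acetate of the target and blocks later butenolide formation.

**Step 12**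
Reactants: 22 (Z)-3-iodobut-2-en-1-yl acetate; 23 carbon monoxide
Product: 24 (Z)-4-acetoxy-2-methylbut-2-enoic acid
Conditions: Pd(OAc)2 (5 mol %), PPh3 (10 mol %), CO (1 atm), H2O (5 equiv), Et3N, DMF, rt
Reagents that add atoms: water, O
Why: Palladium-catalysed hydroxycarbonylation (oxidative addition, CO insertion, hydrolysis) keeps the alkene geometry, and the fast C–I insertion outruns ionisation of the allylic acetate.

**Step 13**
Reactants: 17 C6,C8-diol; 24 (Z)-4-acetoxy-2-methylbut-2-enoic acid
Product: 26 C8 ester (tert-butyl ester and TBS ether still on; C6–OH free), via mixed anhydride 25 (not isolated)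
Conditions: 24, 2,4,6-trichlorobenzoyl chloride, Et3N, toluene, rt; 17, 75 °C (no DMAP)
Reagents that add atoms: none
Why: Yamaguchi esterification run without a nucleophilic catalyst avoids Z-to-E isomerisation, and it acylates only the equatorial C8–OH because the axial C6–OH is flanked by two branched carbons and is syn-axial to the methyl.

**Step 14**
Reactants: 26 protected C8 ester
Product: 28 target CNP0261293.3, via silylated intermediate 27 (not isolated)
Conditions: Me3SiOTf, 2,6-lutidine, CH2Cl2, 0 °C; HF·pyridine, pyridine, THF, 0 °C; pH 6 buffer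
Reagents that add atoms: none
Why: Silyl triflate cleavage turns the tert-butyl ester into a silyl ester while C6–OH is masked as its silyl ether (so no lactonisation), and buffered fluoride then removes all silicon without touching the two carboxylic esters or any stereocentre.

**Compound list**
1 | 3-methylcyclohex-2-en-1-one | CC1=CC(=O)CCC1 | starting material
2 | vinylmagnesium bromide | C=C[Mg]Br | starting material
3 | bromomagnesium enolate of 4 | C=C[C@]1(C)CCCC(O[Mg]Br)=C1 | intermediate
4 | (R)-3-ethenyl-3-methylcyclohexan-1-one | C=C[C@]1(C)CCCC(=O)C1 | intermediate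
5 | (R)-5-ethenyl-5-methylcyclohex-2-en-1-one | C=C[C@]1(C)CC=CC(=O)C1 | intermediate
6 | (1S,4R,6S)-4-ethenyl-4-methyl-7-oxabicyclo[4.1.0]heptan-2-one | C=C[C@]1(C)C[C@@H]2O[C@@H]2C(=O)C1 | intermediate
7 | lithium enolate of 6 | C=C[C@]1(C)C[C@@H]2O[C@@H]2C(O[Li])=C1 | intermediate
8 | 3-bromo derivative of 6 (C5–Br, both epimers) | C=C[C@]1(C)C[C@@H]2O[C@@H]2C(=O)C1Br | intermediate
9 | 2-bromoprop-2-en-1-ol | C=C(Br)CO | starting material
10 | (2-bromoallyloxy)(tert-butyl)dimethylsilane | C=C(Br)CO[Si](C)(C)C(C)(C)C | intermediate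
11 | [3-(TBS-oxy)prop-1-en-2-yl]lithium | [Li]C(=C)CO[Si](C)(C)C(C)(C)C | intermediate
12 | [3-(TBS-oxy)prop-1-en-2-yl]zinc bromide | Br[Zn]C(=C)CO[Si](C)(C)C(C)(C)C | intermediate
13 | C5-alkenyl epoxy ketone (side chain up, epoxide down) | C=C[C@]1(C)C[C@@H]2O[C@@H]2C(=O)[C@H]1C(=C)CO[Si](C)(C)C(C)(C)C | intermediate
14 | 2-bromoacrylic acid | C=C(Br)C(=O)O | starting material
15 | tert-butyl 2-bromoacrylate | C=C(Br)C(=O)OC(C)(C)C | intermediate
16 | C6 ketone with C7 tert-butyl acrylate and C8–OH | C=C[C@]1(C)C[C@H](O)[C@@H](C(=C)C(=O)OC(C)(C)C)C(=O)[C@H]1C(=C)CO[Si](C)(C)C(C)(C)C | intermediate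
17 | C6,C8-diol | C=C[C@]1(C)C[C@H](O)[C@@H](C(=C)C(=O)OC(C)(C)C)[C@@H](O)[C@H]1C(=C)CO[Si](C)(C)C(C)(C)C | intermediate
18 | but-2-yn-1-ol | CC#CCO | starting material
19 | sodium cyclic vinylalanate | CC1=CCO[Al-]1(OCCOC)OCCOC.[Na+] | intermediate
20 | (Z)-3-iodobut-2-en-1-ol | C/C(I)=C/CO | intermediate
21 | acetic anhydride | CC(=O)OC(C)=O | starting material
22 | (Z)-3-iodobut-2-en-1-yl acetate | C/C(I)=C/COC(C)=O | intermediate
23 | carbon monoxide | [C-]#[O+] | starting material
24 | (Z)-4-acetoxy-2-methylbut-2-enoic acid | OC(=O)/C(C)=C\COC(C)=O | intermediate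
25 | mixed anhydride of 24 with 2,4,6-trichlorobenzoic acid | O=C(OC(=O)/C(C)=C\COC(C)=O)c1c(Cl)cc(Cl)cc1Cl | intermediate
26 | protected target (tert-butyl ester, TBS ether) | C=C[C@]1(C)C[C@H](OC(=O)/C(C)=C\COC(C)=O)[C@@H](C(=C)C(=O)OC(C)(C)C)[C@@H](O)[C@H]1C(=C)CO[Si](C)(C)C(C)(C)C | intermediate
27 | trimethylsilyl ester, C6 trimethylsilyl ether, C15 TBS ether | C=C[C@]1(C)C[C@H](OC(=O)/C(C)=C\COC(C)=O)[C@@H](C(=C)C(=O)O[Si](C)(C)C)[C@@H](O[Si](C)(C)C)[C@H]1C(=C)CO[Si](C)(C)C(C)(C)C | intermediate
28 | CNP0261293.3, (5R,6S,7S,8S,10S) in elemane numbering | C=C[C@]1(C)C[C@H](OC(=O)/C(C)=C\COC(C)=O)[C@@H](C(=C)C(=O)O)[C@@H](O)[C@H]1C(=C)CO | target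

**Step count:** 14 steps in total. The longest linear sequence is 9 steps (1, 2, 3, 4, 6, 8, 9, 13, 14).

**Three steps most likely to fail, each with one fallback**

Step 8. The C7 radical may be over-reduced to the titanium enolate, may add to 15 in Giese fashion, may cyclise onto the C10 vinyl, or the aldol-type product may dehydrate. The fallback sets out from 13 and separates ring opening from coupling. MgBr2·OEt2 opens the epoxide at C7 with inversion to the α-bromo-β-hydroxy ketone F1. F1 is then coupled under NiCl2(dme)/pybox with [1-(tert-butoxycarbonyl)vinyl]zinc bromide F2, made from 15 and activated zinc, and this returns to the route at 16.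

Step 6. The crowded C5 radical may simply be reduced, or the organozinc may attack the epoxy ketone. The fallback sets out from 6 and drops the bromide. Enolate 7 is trapped with Me3SiCl as the trimethylsilyl enol ether F3. F3 is alkenylated in a polar, CuCl-catalysed group transfer from [3-(TBS-oxy)prop-1-en-2-yl](mesityl)iodonium triflate F4, prepared from zinc reagent 12 and MesI(OAc)2/TfOH, and this returns at 13.

Step 13. Acylation of the hindered alcohol may be slow, or the side chain may isomerise from Z to E. The fallback sets out from 17 and builds the Z-alkene on the substrate. DCC coupling with 2-[bis(2,2,2-trifluoroethoxy)phosphoryl]propanoic acid gives the C8 phosphonopropionate F5. Still–Gennari olefination of F5 with 2-oxoethyl acetate (KN(SiMe3)2, 18-crown-6, THF, −78 °C) returns at 26.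

**Further compounds**
F1 | step 8 | α-bromo-β-hydroxy ketone (C7–Br up, C8–OH down) | C=C[C@]1(C)C[C@H](O)[C@@H](Br)C(=O)[C@H]1C(=C)CO[Si](C)(C)C(C)(C)C
F2 | step 8 | [1-(tert-butoxycarbonyl)vinyl]zinc bromide | C=C([Zn]Br)C(=O)OC(C)(C)C
F3 | step 6 | trimethylsilyl enol ether of 6 | C=C[C@]1(C)C[C@@H]2O[C@@H]2C(O[Si](C)(C)C)=C1
F4 | step 6 | [3-(TBS-oxy)prop-1-en-2-yl](mesityl)iodonium triflate | C=C(CO[Si](C)(C)C(C)(C)C)[I+]c1c(C)cc(C)cc1C.[O-]S(=O)(=O)C(F)(F)F
F5 | step 13 | C8 2-[bis(2,2,2-trifluoroethoxy)phosphoryl]propanoate of 17 | C=C[C@]1(C)C[C@H](OC(=O)C(C)P(=O)(OCC(F)(F)F)OCC(F)(F)F)[C@@H](C(=C)C(=O)OC(C)(C)C)[C@@H](O)[C@H]1C(=C)CO[Si](C)(C)C(C)(C)C
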